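**Retrosynthetic overview**

1. The C16 chain is attached last: the target comes from diimide reduction of the cross-metathesis product of a C6-allyl peroxylactone with 1-pentadecene.
2. The C6 quaternary peroxide carbon comes from allylsilane attack on a bicyclic peroxycarbenium ion (from a C6 methoxy peroxyketal); the cis-fused lactone steers the face.
3. The 1,2-dioxane ring (second ring) comes from a hydroperoxy ketal of a methyl ketone adding intramolecularly (oxa-Michael) to a butenolide; C4 dictates C3.
4. The keto-butenolide comes from the key C4–C5 bond: asymmetric vinylogous Michael addition of α-angelica lactone (γ-carbon) to 2-nitropropene, used as an acetonyl-cation (enolonium) equivalent, then a Nef reaction; this sets C4.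
5. Ring order: the lactone ring is carried in from α-angelica lactone; the dioxane ring is closed onto it mid-route.

Assumption 1: skeleton numbering is C1 (lactone C=O), C2 (CH2), C3 (CH–OO), C4 (C(CH3)–O), C5 (ring CH2), C6 (C(CH3)(chain)–OO); the target is (3S,4S,6R) in this numbering and (3R,4aS,7aS) in fused-ring numbering.

Assumption 2: the catalyst of step 2 is used as the pseudo-enantiomer that delivers the (S) quaternary centre; the first run shows the sense, and the same conditions serve for either form.

**Route**

Step 1
Reactants: 1 2-nitropropan-1-ol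
Product: 2 2-nitropropene
Conditions: phthalic anhydride (1.3 equiv), neat, 150 → 180 °C, 110 mmHg, product distilled out as formed; stored cold, used fresh
Reagents that add atoms: none
Why: Dehydration of a β-nitro alcohol through its hydrogen phthalate half-ester (thermal β-elimination), a standard preparation in which the volatile nitroalkene leaves the flask before it can polymerise; no stereocentre.

Step 2
Reactants: 2 2-nitropropene; 3 α-angelica lactone (5-methylfuran-2(3H)-one)
Product: 4 (5S)-5-methyl-5-(2-nitropropyl)furan-2(5H)-one (about 1:1 at the nitro carbon)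
Conditions: 3 (2 equiv), 2 (1 equiv, added over 6 h), N-[3,5-bis(trifluoromethyl)phenyl]-N′-(9-deoxy-epi-quinin-9-yl or 9-deoxy-epi-quinidin-9-yl)thiourea (10 mol %, the one giving 4), toluene, −20 °C
Reagents that add atoms: none
Why: Proposed new method: direct asymmetric vinylogous Michael addition in which the quinuclidine of the catalyst deprotonates 3 to the 2-oxidofuran dienolate (held as a chiral ion pair) while the thiourea hydrogen-bonds the nitro group, so the dienolate γ-carbon (C4) attacks the CH2 terminus (C5) of 2-nitropropene, which acts as an acetonyl-cation (enolonium) equivalent and so joins two carbons that are both donor sites in the normal sense; the closest known reaction type is the amine–thiourea-catalysed γ-selective Michael addition of α-angelica lactone to β-substituted nitroalkenes (γ,γ-disubstituted butenolides in high ee), and catalyst-controlled face selection of the dienolate sets the C4 quaternary centre as S, the nitro-bearing carbon being formed unselectively and erased in step 3.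

Step 3
Reactants: 4 (5S)-5-methyl-5-(2-nitropropyl)furan-2(5H)-one
Product: 5 (S)-5-methyl-5-(2-oxopropyl)furan-2(5H)-one
Conditions: NaNO2 (3 equiv), AcOH (10 equiv), DMSO, 35 °C
Reagents that add atoms: water, O
Why: Nef reaction under weakly acidic nitrosating conditions (nitrosation of the aci-nitro tautomer, hydrolytic collapse to the ketone with loss of nitrogen as N2O), chosen because no strong base is present that could eliminate the β-acyloxy group or attack the butenolide; C4 is untouched and the nitro stereocentre disappears.

Step 4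
Reactants: 5 (S)-5-methyl-5-(2-oxopropyl)furan-2(5H)-one
Product: 7 (4aS,7aS)-3-methoxy-3,4a-dimethyltetrahydrofuro[3,2-c][1,2]dioxin-6(3H)-one (both C6 ketal epimers), via hydroperoxy methyl ketal 6 (not isolated)
Conditions: urea–hydrogen peroxide (5 equiv), Sc(OTf)3 (10 mol %), MeOH, rt; aqueous work-up; then Et2NH (0.5 equiv), CF3CH2OH, rt
Reagents that add atoms: urea–hydrogen peroxide, OO.NC(N)=O; methanol, CO
Why: Sc(OTf)3-catalysed perhydrolysis of the methyl ketone in methanol gives the α-methoxy hydroperoxide 6, whose OOH group then adds to the butenolide by amine-mediated intramolecular 6-exo oxa-Michael addition (hydroperoxide conjugate addition, known for hydroperoxy ketals onto enoates and for tertiary hydroperoxides onto this butenolide type); being tethered through C5, the hydroperoxide can only reach the C3 face syn to C5, so the cis-fused bicycle forms and C3 is set as S by C4, while the ketal carbon is an inconsequential mixture.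

Step 5
Reactants: 7 (4aS,7aS)-3-methoxy-3,4a-dimethyltetrahydrofuro[3,2-c][1,2]dioxin-6(3H)-one
Product: 9 (3R,4aS,7aS)-3-allyl-3,4a-dimethyltetrahydrofuro[3,2-c][1,2]dioxin-6(3H)-one, via peroxycarbenium ion 8 (not isolated)
Conditions: allylSiMe3 (3 equiv), TiCl4 (1.1 equiv), CH2Cl2, −78 °C; H2O quench
Reagents that add atoms: allyltrimethylsilane, C=CC[Si](C)(C)C
Why: Lewis-acid ionisation of the peroxyketal and Hosomi–Sakurai-type capture of the peroxycarbenium ion, a known C–C bond-forming reaction of 3-alkoxy-1,2-dioxanes and -dioxolanes; both epimers of 7 converge on ion 8, whose favoured half-chair has the C4 lactone oxygen pseudo-axial and the C4 methyl and C3–C2 bond pseudo-equatorial, so chair-like axial attack is predicted to occur syn to the lactone oxygen and anti to the C4 methyl (the other face needs a twist-boat or a 1,3-diaxial clash with that methyl), placing allyl cis to the lactone oxygen and the two methyls cis, i.e. C6 = R (to be confirmed by NOE between the two methyl groups).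

Step 6
Reactants: 9 (3R,4aS,7aS)-3-allyl-3,4a-dimethyltetrahydrofuro[3,2-c][1,2]dioxin-6(3H)-one; 10 1-pentadecene
Product: 11 (3R,4aS,7aS)-3-(hexadec-2-en-1-yl)-3,4a-dimethyltetrahydrofuro[3,2-c][1,2]dioxin-6(3H)-one (E/Z mixture, E major)
Conditions: 10 (4 equiv), (H2IMes)(PCy3)Cl2Ru=CHPh (second-generation Grubbs catalyst, 5 mol %), CH2Cl2, 40 °C
Reagents that add atoms: none
Why: Olefin cross-metathesis of the unhindered terminal alkene with excess 1-pentadecene extends allyl to the full C16 chain with loss of ethylene; dialkyl peroxides and lactones tolerate ruthenium carbenes, no stereocentre is touched and the E/Z ratio is irrelevant.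

Step 7
Reactants: 11 (3R,4aS,7aS)-3-(hexadec-2-en-1-yl)-3,4a-dimethyltetrahydrofuro[3,2-c][1,2]dioxin-6(3H)-one
Product: 12 (3R,4aS,7aS)-3-hexadecyl-3,4a-dimethyltetrahydrofuro[3,2-c][1,2]dioxin-6(3H)-one (target)
Conditions: KO2C–N=N–CO2K (15 equiv), AcOH (30 equiv, slow addition), MeOH/CH2Cl2, 0 °C → rt
Reagents that add atoms: none
Why: Diimide reduction (concerted syn transfer of H2 from HN=NH) saturates the C=C bond without cleaving the O–O bond, which catalytic hydrogenation would not spare; no stereocentre is affected and the product is the target.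

**Compound list**

1 | 2-nitropropan-1-ol (racemic) | CC(CO)[N+](=O)[O-] | starting material
2 | 2-nitropropene | CC(=C)[N+](=O)[O-] | intermediate
3 | α-angelica lactone, 5-methylfuran-2(3H)-one | CC1=CCC(=O)O1 | starting material
4 | (5S)-5-methyl-5-(2-nitropropyl)furan-2(5H)-one, epimers at the nitro carbon | CC(C[C@]1(C)OC(=O)C=C1)[N+](=O)[O-] | intermediate
5 | (S)-5-methyl-5-(2-oxopropyl)furan-2(5H)-one | CC(=O)C[C@]1(C)OC(=O)C=C1 | intermediate
6 | (5S)-5-(2-hydroperoxy-2-methoxypropyl)-5-methylfuran-2(5H)-one, epimers at the ketal carbon | COC(C)(OO)C[C@]1(C)OC(=O)C=C1 | intermediate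
7 | (4aS,7aS)-3-methoxy-3,4a-dimethyltetrahydrofuro[3,2-c][1,2]dioxin-6(3H)-one, both ketal epimers | COC1(C)C[C@]2(C)OC(=O)C[C@@H]2OO1 | intermediate
8 | (4aS,7aS)-3,4a-dimethyl-6-oxo-4,4a,7,7a-tetrahydro-6H-furo[3,2-c][1,2]dioxin-2-ium, peroxycarbenium ion (chlorotitanate counter-ion) | CC1=[O+]O[C@H]2CC(=O)O[C@@]2(C)C1 | intermediate
9 | (3R,4aS,7aS)-3-allyl-3,4a-dimethyltetrahydrofuro[3,2-c][1,2]dioxin-6(3H)-one | C=CC[C@]1(C)C[C@]2(C)OC(=O)C[C@@H]2OO1 | intermediate
10 | 1-pentadecene | CCCCCCCCCCCCCC=C | starting material
11 | (3R,4aS,7aS)-3-[(E)-hexadec-2-en-1-yl]-3,4a-dimethyltetrahydrofuro[3,2-c][1,2]dioxin-6(3H)-one (E shown, Z also present) | CCCCCCCCCCCCC/C=C/C[C@]1(C)C[C@]2(C)OC(=O)C[C@@H]2OO1 | intermediate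
12 | (3R,4aS,7aS)-3-hexadecyl-3,4a-dimethyltetrahydrofuro[3,2-c][1,2]dioxin-6(3H)-one; (3S,4S,6R) in skeleton numbering | CCCCCCCCCCCCCCCC[C@]1(C)C[C@]2(C)OC(=O)C[C@@H]2OO1 | target

**Step count and risks**

Total steps: 7. Longest linear sequence: 7 (1 → 2 → 4 → 5 → 7 → 9 → 11 → 12); 6 steps from α-angelica lactone.

The three steps most likely to fail are steps 2, 5 and 4.

Step 2 (enantioselectivity and oligomerisation with a β-unsubstituted nitroalkene). The fallback sets out from 3 (with 2) and comes back at 5. It gives up catalyst control in the bond-forming step and takes the stereochemistry from a resolution. The Michael addition is run with DABCO to give racemic 5-methyl-5-(2-nitropropyl)furan-2(5H)-one F1. The same Nef reaction then gives racemic 5-methyl-5-(2-oxopropyl)furan-2(5H)-one F2. F2 is resolved by preparative chromatography on an amylose tris(3,5-dimethylphenylcarbamate) phase (supercritical CO2/2-propanol). The (S)-enantiomer is 5; the unwanted (R)-5-methyl-5-(2-oxopropyl)furan-2(5H)-one F3 is set aside.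

Step 5 (face selectivity is a prediction, and the Lewis acid may degrade the peroxide). The fallback sets out from 5 and comes back at 12. It replaces the peroxycarbenium alkylation by radical hydroperoxysilylation and accepts loss of control at C6.
- Wittig olefination of 5 with the salt-free ylide from hexadecyltriphenylphosphonium bromide (NaN(SiMe3)2, THF, −78 °C) gives (S)-5-methyl-5-(2-methyloctadec-2-en-1-yl)furan-2(5H)-one F5 as an E/Z mixture. The basic ylide may itself cause β-elimination of the acyloxy group in 5.
- Isayama–Mukaiyama peroxidation (Co(acac)2, O2, Et3SiH, 1,2-dichloroethane) places the peroxide at the tertiary carbon and gives (5S)-5-methyl-5-[2-methyl-2-(triethylsilylperoxy)octadecyl]furan-2(5H)-one F6, about 1:1 at C6.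
- HF·pyridine frees (5S)-5-(2-hydroperoxy-2-methyloctadecyl)-5-methylfuran-2(5H)-one F7.
- Et2NH in CF3CH2OH closes the dioxane ring to give 12 together with its C6 epimer (3S,4aS,7aS)-3-hexadecyl-3,4a-dimethyltetrahydrofuro[3,2-c][1,2]dioxin-6(3H)-one F8, which is removed by HPLC.

Step 4 (acid-catalysed perhydrolysis of a hindered ketone beside a butenolide may stall, or add methanol to the enoate). The fallback sets out from 5 and comes back at 6, and from there at 7. It makes the hydroperoxy ketal from a carbonyl oxide instead. The ketone of 5 is methylenated under non-basic conditions (Zn, CH2Br2, TiCl4, THF) to (S)-5-methyl-5-(2-methylallyl)furan-2(5H)-one F4. The electron-rich 1,1-disubstituted alkene is then ozonised selectively (O3, CH2Cl2/MeOH, −78 °C, Sudan Red 7B end point). The ketone oxide from Criegee cleavage is trapped by methanol to give 6 directly, which is cyclised with Et2NH in CF3CH2OH as in the route.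

**Further compounds**

F1 | step 2 | racemic 5-methyl-5-(2-nitropropyl)furan-2(5H)-one | CC(CC1(C)OC(=O)C=C1)[N+](=O)[O-]
F2 | step 2 | racemic 5-methyl-5-(2-oxopropyl)furan-2(5H)-one | CC(=O)CC1(C)OC(=O)C=C1
F3 | step 2 | (R)-5-methyl-5-(2-oxopropyl)furan-2(5H)-one | CC(=O)C[C@@]1(C)OC(=O)C=C1
F4 | step 4 | (S)-5-methyl-5-(2-methylallyl)furan-2(5H)-one | CC(=C)C[C@]1(C)OC(=O)C=C1
F5 | step 5 | (S)-5-methyl-5-(2-methyloctadec-2-en-1-yl)furan-2(5H)-one | CCCCCCCCCCCCCCCC=C(C)C[C@]1(C)OC(=O)C=C1
F6 | step 5 | (5S)-5-methyl-5-[2-methyl-2-(triethylsilylperoxy)octadecyl]furan-2(5H)-one | CCCCCCCCCCCCCCCCC(C)(OO[Si](CC)(CC)CC)C[C@]1(C)OC(=O)C=C1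
F7 | step 5 | (5S)-5-(2-hydroperoxy-2-methyloctadecyl)-5-methylfuran-2(5H)-one | CCCCCCCCCCCCCCCCC(C)(OO)C[C@]1(C)OC(=O)C=C1
F8 | step 5 | (3S,4aS,7aS)-3-hexadecyl-3,4a-dimethyltetrahydrofuro[3,2-c][1,2]dioxin-6(3H)-one | CCCCCCCCCCCCCCCC[C@@]1(C)C[C@]2(C)OC(=O)C[C@@H]2OO1
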